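Everything rests on cutting the target back to its most crowded fragment: the C5–C10 bond with its two cis methyl groups and the four ring bonds C4–C5, C5–C6, C1–C10 and C9–C10. This fragment has a local twofold axis that exchanges ring A and ring B (C3 with C8, C4 with C9). A Weiss–Cook condensation of biacetyl with two molecules of dimethyl 3-oxoglutarate assembles it in one operation as a cis-fused bis-cyclopentanone that still lacks C2 and C7. The precursor needs no preparation, since both components are purchased. Enantiotopic double enolisation, insertion of C2 and C7 and separate elaboration of the two enone rings complete the synthesis.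

Key step: step 1

Convention: drimane numbering is used throughout. C3 is oxygenated, C4 is gem-dimethyl, C5 and C10 are the fusion carbons, C8 is the methylene carbon, and C9 bears C11. β is the face carrying the two angular methyl groups in the usual orientation (ring A left, C10 above C5). In 4–6 the bridgeheads are C5 and C10, the carbonyl or enol carbons are C3 and C8, and the flanking carbons are C1, C4, C6 and C9.

The lithium amide enantiomer is chosen to remove protons from C1 and C6. Both enantiomers of the base are equally available.

Step 1
Reactants: 1 biacetyl; 2 dimethyl 3-oxoglutarate (2 equiv)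
Product: 4 cis-1,5-dimethylbicyclo[3.3.0]octane-3,7-dione (meso), via tetraester 3 (not isolated)
Conditions: NaHCO3, H2O (pH ca. 8), rt; then aq HCl, AcOH, reflux
Reagents that add atoms: none
Why: Weiss–Cook condensation, a cascade of two aldol and two Michael additions in buffered water. One α-carbon of the first oxoglutarate adds to a carbonyl of 1 and its other α-carbon closes the first ring by intramolecular aldol addition, a 5-(enolexo)-exo-trig closure through the ester enol, after which loss of water leaves a 4-hydroxycyclopentenone. The second oxoglutarate adds to this enone in Michael fashion, the remaining tertiary hydroxy group leaves as water to unveil a new enone, and the last α-carbon closes the second ring by a 5-exo-trig intramolecular Michael addition to give 3, whose four esters are hydrolysed and lost as CO2 in hot acid. The two new stereocentres C5 and C10 are controlled by ring strain alone, because trans fusion of two five-membered rings across a fully substituted bond is prohibitively strained, so the second ring must close on the side that places both methyl groups cis and 4 is meso. The selectivity needed is clean one-to-two stoichiometry without oligomers; it is secured because the intermediate cyclopentenone is a far better acceptor than 1 is a carbonyl partner, the earlier additions are reversible, and the stabilised bis-enol form of 3 separates from the aqueous medium.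

Step 2
Reactants: 4 cis-1,5-dimethylbicyclo[3.3.0]octane-3,7-dione
Product: 5 (1S,5S)-1,5-dimethyl-3,7-bis(trimethylsilyloxy)bicyclo[3.3.0]octa-2,6-diene (enol double bonds C1=C3 and C6=C8)
Conditions: C2-symmetric bis(1-phenylethyl)amine (the enantiomer that delivers (1S,5S)-5), n-BuLi, LiCl, THF; Me3SiCl (internal quench), −100 to −78 °C
Reagents that add atoms: chlorotrimethylsilane, C[Si](C)(C)Cl
Why: Enantiotopic-group-selective deprotonation with a chiral lithium amide under internal silyl quench, a known desymmetrisation of cis-bicyclo[3.3.0]octan-3-ones: the C1/C6 methylenes are homotopic to each other and enantiotopic to C4/C9, so the same preference acts on both rings, a mismatched second event is diverted into an achiral regioisomer that is removed after step 4 (Horeau-type amplification), and although no new stereocentre forms, the meso compound becomes chiral here, which fixes the absolute configuration at C5 and C10.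

Step 3
Reactants: 5 bis(silyl enol ether)
Product: 6 bis(siloxycyclopropane) derived from 5 (CH2 groups C2 and C7 added across C1=C3 and C6=C8 on the β face)
Conditions: Et2Zn, CH2I2, Et2O, 0 °C to rt
Reagents that add atoms: diiodomethane, ICI
Why: Furukawa-type Simmons–Smith cyclopropanation, reliable for electron-rich silyl enol ethers and expected on the convex β face (these cyclopropane centres are erased in step 4); a plain methylene is transferred because dichlorocarbene would leave C2 and C7 chlorinated after ring opening.

Step 4
Reactants: 6 bis(siloxycyclopropane)
Product: 8 (4aS,8aS)-4a,8a-dimethyl-4a,8a-dihydronaphthalene-2,6(1H,5H)-dione (bis-enone C1=C2–C3=O and C6=C7–C8=O), via bis(β-chloro ketone) 7 (not isolated)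
Conditions: FeCl3, DMF, 0 °C to rt; extractive work-up, crude; NaOAc, MeOH, reflux
Reagents that add atoms: none
Why: Ito–Saegusa ring expansion: FeCl3 oxidises each siloxycyclopropane and the internal C1–C3 or C6–C8 bond breaks to the more stable secondary β-keto radical, which takes up chlorine to give 7, and acetate-promoted E1cB loss of HCl then gives the two enones without touching C5 or C10.

Step 5
Reactants: 8 bis-enone
Product: 9 8-mono(ethylene ketal) of 8
Conditions: HOCH2CH2OH (1.0 equiv), p-TsOH (cat.), benzene, reflux (Dean–Stark), stopped at partial conversion
Reagents that add atoms: ethylene glycol, OCCO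
Why: Acid-catalysed ketalisation with one equivalent of diol: the twofold axis makes the two carbonyl groups homotopic so only one mono-ketal exists (the ketalised ring is thereby defined as ring B), the quaternary γ-carbons exclude double-bond migration, and unreacted 8 as well as hydrolysed bis-ketal are recycled.

Step 6
Reactants: 9 mono-ketal
Product: 10 4,4-dimethyl derivative of 9 (ring A: C1=C2–C3=O next to quaternary C4)
Conditions: KOt-Bu (3 equiv), MeI (excess), THF/t-BuOH, 0 °C to rt
Reagents that add atoms: iodomethane, CI
Why: Exhaustive enolate alkylation: in ring A C2 is vinylic and C10 carries no hydrogen, so C4 is the only carbon that can be deprotonated and is methylated twice (a tactic proven for α′-carbons next to a quaternary centre in enones), no stereocentre arises, and ring B is inert as its ketal.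

Step 7
Reactants: 10 dimethylated enone ketal
Product: 12 (3S,5S,10R)-3β-hydroxy-4,4,5β,10β-tetramethyl-cis-decal-6-en-8-one ethylene ketal, via saturated ketone 11 (not isolated)
Conditions: Li (excess), NH3(l)/THF, −78 °C; then MeOH, −78 to −33 °C; NH4Cl
Reagents that add atoms: none
Why: Birch-type dissolving-metal reduction: the enone is saturated via its enolate, methanol releases ketone 11, and its ketyl is reduced to the thermodynamically preferred equatorial alcohol, which is 3β (3S) because quaternary C4 holds ring A in the chair that keeps C4 equatorial on ring B and the C5 methyl equatorial on ring A, while the isolated C6=C7 bond is not an electron acceptor under these conditions.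

Step 8
Reactants: 12 hydroxy ketal
Product: 13 (3S,5S,10R)-3β-hydroxy-4,4,5β,10β-tetramethyl-cis-decal-6-en-8-one
Conditions: 1 M HCl, THF, rt
Reagents that add atoms: water, O
Why: Acid-catalysed ketal hydrolysis, fast for an allylic ketal because the oxocarbenium ion is conjugated, and mild enough to leave the hindered secondary alcohol and all stereocentres untouched.

Step 9
Reactants: 13 hydroxy enone
Product: 14 (3S,5S,9S,10R)-3β-hydroxy-9β-(hydroxymethyl)-4,4,5β,10β-tetramethyl-cis-decal-6-en-8-one
Conditions: LiN(i-Pr)2 (2.2 equiv), THF, −78 °C; monomeric CH2O (THF solution from cracked paraformaldehyde), −78 °C; AcOH, −78 °C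
Reagents that add atoms: formaldehyde, C=O
Why: Aldol addition of the cross-conjugated lithium dienolate (C9 is the only acidic carbon since C5 is quaternary and C7 vinylic) to formaldehyde: with C4 pseudo-equatorial on ring B the α face of C9 is closed by the adjacent pseudo-axial C10–C1 bond and by ring A folded beneath, whereas the convex β face offers only a 1,3-contact with the C5 methyl group, so the small electrophile should enter axially from the β face, and the cold acidic quench prevents equilibration to the more stable 9α epimer.

Step 10
Reactants: 14 aldol enone
Product: 15 (3S,5S,9S,10R)-3β-hydroxy-9β-(hydroxymethyl)-4,4,5β,10β-tetramethyl-cis-decalin-8-one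
Conditions: H2 (1 atm), Pd/C, EtOAc, rt
Reagents that add atoms: none
Why: Heterogeneous catalytic hydrogenation of the conjugated C6=C7 bond under neutral conditions, which creates no stereocentre and leaves the epimerisable C9 centre and the β-hydroxy ketone intact.

Step 11
Reactants: 15 keto diol
Product: 16 (3S,5S,9S,10R)-9β-(hydroxymethyl)-4,4,5β,10β-tetramethyl-8-methylene-cis-decalin-3β-ol
Conditions: Zn, CH2Br2, TiCl4, THF (pre-aged reagent, excess); 15 in CH2Cl2, 0 °C to rt
Reagents that add atoms: dibromomethane, BrCBr
Why: Lombardo methylenation with the non-basic gem-dimetallic reagent, chosen because it converts enolisable ketones without α-epimerisation or β-elimination and tolerates free hydroxy groups when used in excess, so C9 stays as set and stops being epimerisable.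

Step 12
Reactants: 16 methylene diol; 17 umbelliferone
Product: 18 7-coumarinyl ether at C11 of 16 with free 3β-hydroxy group
Conditions: PPh3, DIAD, THF, 0 °C to rt
Reagents that add atoms: none
Why: Mitsunobu etherification: only the primary C11 hydroxy group gives an oxyphosphonium salt that can be displaced, the 3β-hydroxy group next to quaternary C4 being too hindered for substitution, and the acidic phenol 17 attacks C11 in SN2 fashion without touching a stereocentre.

Step 13
Reactants: 18 deacetyl derivative of the target
Product: 19 target
Conditions: Ac2O, DMAP, pyridine, rt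
Reagents that add atoms: acetic anhydride, CC(=O)OC(C)=O
Why: DMAP-catalysed acylation of the equatorial secondary alcohol with retention at C3, under which the aryl ether, the coumarin lactone and the exocyclic alkene are inert.

Compound list
1 | biacetyl (butane-2,3-dione) | CC(=O)C(C)=O | starting material
2 | dimethyl 3-oxoglutarate | COC(=O)CC(=O)CC(=O)OC | starting material
3 | tetramethyl cis-1,5-dimethyl-3,7-dioxobicyclo[3.3.0]octane-2,4,6,8-tetracarboxylate (largely bis-enol; ester-bearing carbons labile) | O=C1C(C(=O)OC)[C@]2(C)C(C(=O)OC)C(=O)C(C(=O)OC)[C@]2(C)C1C(=O)OC | intermediate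
4 | cis-1,5-dimethylbicyclo[3.3.0]octane-3,7-dione (meso) | C[C@]12CC(=O)C[C@@]1(C)CC(=O)C2 | intermediate
5 | (1S,5S)-1,5-dimethyl-3,7-bis(trimethylsilyloxy)bicyclo[3.3.0]octa-2,6-diene | C[Si](C)(C)OC1=C[C@]2(C)CC(O[Si](C)(C)C)=C[C@]2(C)C1 | intermediate
6 | bis(siloxycyclopropane), C2 and C7 methylenes on the β face | C[Si](C)(C)O[C@]13C[C@H]1[C@]2(C)C[C@@]4(O[Si](C)(C)C)C[C@H]4[C@]2(C)C3 | intermediate
7 | 1,6-dichloro-5β,10β-dimethyl-cis-decalin-3,8-dione (C1 and C6 unassigned) | O=C1CC(Cl)[C@]2(C)CC(=O)CC(Cl)[C@]2(C)C1 | intermediate
8 | (4aS,8aS)-4a,8a-dimethyl-4a,8a-dihydronaphthalene-2,6(1H,5H)-dione | O=C1C=C[C@]2(C)CC(=O)C=C[C@]2(C)C1 | intermediate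
9 | 8-mono(ethylene ketal) of 8 | C12(OCCO1)C=C[C@]3(C)CC(=O)C=C[C@]3(C)C2 | intermediate
10 | 4,4-dimethyl derivative of 9 | C12(OCCO1)C=C[C@]3(C)C(C)(C)C(=O)C=C[C@]3(C)C2 | intermediate
11 | 1,2-dihydro derivative of 10 (saturated C3 ketone) | C12(OCCO1)C=C[C@]3(C)C(C)(C)C(=O)CC[C@]3(C)C2 | intermediate
12 | (3S,5S,10R)-3β-alcohol, C8 ethylene ketal, C6=C7 | C12(OCCO1)C=C[C@]3(C)C(C)(C)[C@@H](O)CC[C@]3(C)C2 | intermediate
13 | (3S,5S,10R)-3β-hydroxy-4,4,5β,10β-tetramethyl-cis-decal-6-en-8-one | O=C1C=C[C@]2(C)C(C)(C)[C@@H](O)CC[C@]2(C)C1 | intermediate
14 | (3S,5S,9S,10R)-9β-hydroxymethyl derivative of 13 | O=C1C=C[C@]2(C)C(C)(C)[C@@H](O)CC[C@]2(C)[C@H]1CO | intermediate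
15 | (3S,5S,9S,10R)-6,7-dihydro derivative of 14 | O=C1CC[C@]2(C)C(C)(C)[C@@H](O)CC[C@]2(C)[C@H]1CO | intermediate
16 | (3S,5S,9S,10R)-9β-(hydroxymethyl)-4,4,5β,10β-tetramethyl-8-methylene-cis-decalin-3β-ol | C=C1CC[C@]2(C)C(C)(C)[C@@H](O)CC[C@]2(C)[C@H]1CO | intermediate
17 | umbelliferone (7-hydroxycoumarin) | Oc1ccc2ccc(=O)oc2c1 | starting material
18 | deacetyl derivative of the target | C=C1CC[C@]2(C)C(C)(C)[C@@H](O)CC[C@]2(C)[C@H]1COc1ccc2ccc(=O)oc2c1 | intermediate
19 | target, (3S,5S,9S,10R) | C=C1CC[C@]2(C)C(C)(C)[C@@H](OC(C)=O)CC[C@]2(C)[C@H]1COc1ccc2ccc(=O)oc2c1 | target

Total step count: 13. Longest linear sequence: 13 steps (from 1 and 2).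

Steps most likely to fail

Risk 1 (step 9). Formaldehyde may attack the α face of the dienolate. Alternatively, the kinetically formed and less stable 9β centre may equilibrate by enolisation or retro-aldol cleavage before the quench.
- Fallback, from 13 back to 14: the stereocentre is set by C–H instead of C–C bond formation.
- The aldol addition is accepted as it falls and gives the 9α-hydroxymethyl epimer of 14 F1.
- LiN(i-Pr)2 (3.3 equiv, THF, −78 to −40 °C) converts this into its enolate bis-alkoxide.
- Kinetic protonation at −78 °C with a bulky acid (2,6-di-tert-butyl-4-methylphenol) on the same accessible α face pushes C11 to the β face and delivers 14.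

Risk 2 (step 7). Electron transfer may cleave an allylic C–O bond of the ketal. Protonation of the ketyl-derived carbanion may also fail to follow the thermodynamic preference, which would erode the configuration at C3.
- Fallback, from 10 back to 12: two hydride reductions under reagent control.
- Conjugate reduction with [(Ph3P)CuH]6 (toluene, rt) touches only the enone and gives 11, now isolated.
- (R)-Me-CBS oxazaborolidine with BH3·SMe2 then reduces the ketone. Quaternary C4 acts as the large substituent and the C2 methylene as the small one, which directs hydride to the α face and gives 12.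
- No compound outside the list is made (F0).

Risk 3 (step 2). Discrimination between the enantiotopic methylene pairs may be too low, so that 8 emerges from step 4 with insufficient enantiomeric purity.
- Fallback, from 8 back to 8: resolution through covalent diastereomers replaces kinetic selection.
- Both carbonyl groups are ketalised with (2R,3R)-butane-2,3-diol (p-TsOH, benzene, Dean–Stark). This gives the bis-ketal of 8 F2 together with the diastereomeric bis-ketal of the mirror-image enone F3.
- The two are separated by crystallisation or chromatography, and aqueous HCl in THF releases enantiopure 8 from the bis-ketal F2.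

Further compounds
F1 | step 9 | (3S,5S,9R,10R)-3β-hydroxy-9α-(hydroxymethyl)-4,4,5β,10β-tetramethyl-cis-decal-6-en-8-one | O=C1C=C[C@]2(C)C(C)(C)[C@@H](O)CC[C@]2(C)[C@@H]1CO
F0 | step 7 | none | none
F2 | step 2 | bis[(2R,3R)-butane-2,3-diyl ketal] of 8 | C12(O[C@H](C)[C@@H](C)O1)C=C[C@]3(C)CC4(O[C@H](C)[C@@H](C)O4)C=C[C@]3(C)C2
F3 | step 2 | bis[(2R,3R)-butane-2,3-diyl ketal] of the mirror image of 8 | C12(O[C@H](C)[C@@H](C)O1)C=C[C@@]3(C)CC4(O[C@H](C)[C@@H](C)O4)C=C[C@@]3(C)C2
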